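Reading an order in partner straight from its charge is the trap here: Tuesday's run stops at 60.0 % product with 38.5 % substrate unreacted, so you need the partner present at the moment asked about, not the partner charged.

in all of them: free catalyst 1 mol%

| flask | substrate | partner | remark |
|---|---|---|---|
| Thursday's | 0.022 M | 0.75 equiv | run made earlier |
| Tuesday's | 0.022 M | 3 equiv | run made earlier |
| Wednesday's | 0.033 M | 1.5 equiv | run made earlier |
| flask | 0.022 M | 1.50 equiv |  |

| run | time / min | product / % | substrate / % |
|---|---|---|---|
| Thursday's | 1.33 | 7.2 | 92.8 |
| Thursday's | 4.00 | 16.1 | 84.5 |
| Thursday's | 8.00 | 17.2 | 81.0 |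
| Thursday's | 12.0 | 20.0 | 79.9 |
| Thursday's | 15.0 | 19.9 | 77.4 |
| Tuesday's | 1.33 | 15.8 | 81.5 |
| Tuesday's | 4.00 | 39.7 | 59.8 |
| Tuesday's | 8.00 | 56.9 | 43.7 |
| Tuesday's | 12.0 | 60.1 | 38.6 |
| Tuesday's | 15.0 | 60.0 | 38.5 |
| Wednesday's | 3.00 | 27.3 | 70.0 |
| Wednesday's | 6.00 | 42.2 | 57.2 |
| Wednesday's | 10.0 | 47.3 | 52.9 |
| Wednesday's | 12.0 | 48.3 | 52.5 |
| Wednesday's | 15.0 | 48.0 | 53.8 |

(readings scatter by 1 percentage point)

- apparent order in free catalyst when 10 % of the substrate are converted (percent change of the rate of making product for one percent more free catalyst charged)
- apparent order in partner when 10 % of the substrate are converted (percent change of the rate of making product for one percent more partner charged)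
- factor on the rate of making product when 10 % of the substrate are converted if partner is charged twice over

- the numbers in the tables scatter by 1 percentage point (one standard deviation)
- steps thought possible: partner + free catalyst <-> catalyst intermediate A; catalyst intermediate A -> catalyst intermediate B; substrate + catalyst intermediate B -> catalyst intermediate C; catalyst intermediate C -> free catalyst + product; partner -> decomposed reagent

My own reckoning joins two ends, a rate proportional to partner at low partner and a ceiling at high partner:

rate = ceiling × partner / (half-speed partner + partner)

From Thursday's charge to Tuesday's, partner rises 4.00 times, while product at 1.33 min rises 2.19 times. Solving for the one unknown gives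

half-speed partner = 0.0437 M

This is the partner at which the rate stands at half its ceiling. Thursday's early rate then puts the ceiling at 0.00434 M min⁻¹. Thursday's gap to its plateau gives a reading for partner loss of 0.338 min⁻¹. For this flask, charged with 0.0330 M partner, the mark is 10 % of the substrate converted:

time to the mark = 1.18 min
partner then = 0.0222 M
local order = half-speed partner / (half-speed partner + partner then) = 0.663

The weak link is that this holds the partner at the mark fixed. More partner shortens the time to the mark, and that time shrinks by the order at the charge, 0.570, so the fraction of partner lost by the mark shrinks too: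

order in partner = 0.663 × (1 + loss × time × 0.570) = 0.813
order in free catalyst = 1 + 0.663 × loss × time = 1.26

With partner doubled, the mark comes at 0.842 min, sooner, with 0.0497 M partner, so the factor is 1.58.

The forecast, made from the same runs, says of the early rates “which suggests saturation”. It gives 1.25 (1.05 to 1.45), 0.83 (0.6 to 1.05) and 1.55 (1.35 to 1.85), which differ a little from mine.

The flask gives 1.2, 0.82 and 1.56, inside the forecast's ranges.

    partner + free catalyst ⇌ catalyst intermediate A (K = 880 L mol⁻¹, k = 9.00 L mol⁻¹ s⁻¹)
    catalyst intermediate A → catalyst intermediate B (k = 0.810 s⁻¹)
    substrate + catalyst intermediate B → catalyst intermediate C (k = 33.0 L mol⁻¹ s⁻¹)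
    catalyst intermediate C → free catalyst + product (k = 73.0 s⁻¹)
    partner → decomposed reagent (k = 0.00420 s⁻¹)

At the start of this flask, decomposition uses partner 2.1 times as fast as the forward direction of the first step alone. Tuesday's run is this flask's recipe with partner doubled, and it passed the mark before its first reading of 15.8 % product. With the reckoned 0.0497 M partner there, the half-speed partner gives it a local order of 0.468.

The earlier runs and the new flask were generated by integration from invented constants.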